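The readings come from a simulation for substances that don't exist; the scatter is artificial.

Answer 3 questions about one flask, in which Z replaces E on the complex Q, first giving L, then X.

| setting | east | flask |
|---|---|---|
| Q | 0.0020 M | 0.0020 M |
| Z | 1 mM | 1.00 mM |
| E | 2 mM | 2.00 mM |
| remark | the very flask that is asked about, followed so far |  |
| time |  | 8.0 min |

- east (time / s: X / %, L / %): 10.0: 19.2, 6.0; 15.0: 19.1, 5.2; 30.0: 19.1, 3.9; 50.0: 18.8, 3.8; 90.0: 18.6, 2.8

(scatter of a reading: 0.3 percentage points)

- time, not beyond 8.0 min, at which the flask holds most X
- the amount of X, in percent of the Q charged, at that time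
- the first time at which X reaches 9.6 %, in the same percent

- a reading or a percentage of E counts all its forms, free or not

Start from the ledger of Z. Each X holds two Z, and X on every Q needs more Z than this flask was charged, so Z is the limiting reagent. Halve the Z charged and divide by the Q charged: that is the ceiling, the most X the charges allow, 25.0 %.

Now turn the question round. A late top needs X climbing toward the ceiling, with Z held in neither L nor X shrinking. Read the east run. X goes from 19.2 % at 10.0 s to 18.6 % at 90.0 s, with a scatter of 0.3 percentage points. Twice the ceiling, less 2X, less L, gives that unheld Z: it grows from 5.60 % to 10.0 % of the Q charged. The first reading stands 5.8 points under the ceiling. So my own reckoning is a shallow, early top near that reading.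

The forecast puts the top at 0.15 min (0.07 min to 0.3 min) with 19.4 % (19 % to 20.3 %), and X at 9.6 % after 3.2 s (1.5 s to 5.5 s). In its words, “X overshoots and declines”.

This flask tops at 19.2 % at 0.342 min and reaches 9.6 % at 1.32 s. The forecast's height holds. Its top comes earlier than the flask's, beyond its range, and its first passage later, also beyond its range. The top is flat: X stands at 18.8 % at 0.171 min and 19.0 % at 0.685 min.

    Q + Z ⇌ E + L (K = 0.740, k = 1700 /M/s)
    2 Q → D (k = 17.0 /M/s)
    J ⇌ E, rate k3*(cs3 - [E]) while solid is left; crystals form when [E] > cs3 (solubility = 0.750 mM, k = 1.70 /s)
    L + Z ⇌ E + X (K = 22.0, k = 1100 /M/s)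

This flask's top is 76.8 % of the ceiling. Part of what holds this flask's top down is the depletion of Z: in the run with [Z] held at its charge, the top rises from 19.2 % to 87.8 %. Now charge 0.0040 M of Z, other charges held: the ceiling becomes 100 %. That neighbour flask tops at 83.3 %, which is 83.3 % of its ceiling.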